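**Retrosynthetic overview**

- The strategy rests on two carbons. C7 is a benzylic carbinol carbon bearing ring B (3,4-dimethoxyphenyl), so it is the CH2 carbon of a veratryl silyl ether whose C–H bond is activated by the α-oxygen and the electron-rich ring. C8 bears ring A and the C9 methyl, so it maps onto the carbenoid carbon of a ring A aryldiazoacetate whose ester is the masked methyl.
- The key disconnection is C7–C8: one enantioselective intermolecular rhodium-carbenoid C–H insertion forms this bond and both stereocentres (7S,8S). No ring is formed anywhere; both benzene rings are bought.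
- Ring A enters as an aryl bromide, because a carbenoid would cyclopropanate the allyl group. The diazo ester is made from 4-bromo-2-methoxyphenol by ortho-iodination, silylation and Pd-catalysed coupling of the C–I bond with ethyl diazoacetate.
- After the key step: CO2Et → CH2OH → CH2OTs → CH3, Stille allylation at C–Br, then removal of both silyl groups.

Key step: step 5

Assumption: Rh2(R-PTAD)4 is taken to favour the (2S,3S) insertion product; the sense of induction on this ortho-substituted donor must be confirmed on the first batch (MTPA esters of a desilylated sample), and the mirror-image catalyst Rh2(S-PTAD)4 would replace it with no other change if the antipode predominates.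

**Route**

Step 1
Reactants: 1 4-bromo-2-methoxyphenol
Product: 2 4-bromo-2-iodo-6-methoxyphenol
Conditions: NaI, NaOH, aq. NaOCl, MeOH, 0 °C; then aq. Na2S2O3, HCl to pH 5
Reagents that add atoms: sodium iodide, [Na+].[I-]
Why: Electrophilic aromatic iodination of the phenoxide by hypoiodite made in the flask; the para position is blocked by bromine, so the phenoxide oxygen should direct iodine to its only free ortho carbon rather than to the position para to OMe.

Step 2
Reactants: 2 4-bromo-2-iodo-6-methoxyphenol
Product: 3 (4-bromo-2-iodo-6-methoxyphenoxy)(tert-butyl)dimethylsilane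
Conditions: TBSCl, imidazole, DMF, rt to 40 °C
Reagents that add atoms: tert-butyldimethylsilyl chloride, CC(C)(C)[Si](C)(C)Cl
Why: Imidazole-promoted O-silylation of a phenol; the phenol is flanked on both sides but should still silylate in DMF with mild warming.

Step 3
Reactants: 3 (4-bromo-2-iodo-6-methoxyphenoxy)(tert-butyl)dimethylsilane; 4 ethyl diazoacetate
Product: 5 ethyl 2-[5-bromo-2-(tert-butyldimethylsilyloxy)-3-methoxyphenyl]-2-diazoacetate
Conditions: Pd(PPh3)4 (5 mol %), Ag2CO3 (0.5 equiv), Et3N, toluene, rt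
Reagents that add atoms: none
Why: Palladium-catalysed cross-coupling of an aryl iodide with the C–H bond of an acceptor diazo compound (oxidative addition of zerovalent palladium at C–I, silver-assisted transfer of the deprotonated diazoacetate, reductive elimination); at room temperature it should be selective for C–I over C–Br and keep the diazo group.

Step 4
Reactants: 6 3,4-dimethoxybenzyl alcohol
Product: 7 tert-butyl[(3,4-dimethoxyphenyl)methoxy]dimethylsilane
Conditions: TBSCl, imidazole, CH2Cl2, rt
Reagents that add atoms: tert-butyldimethylsilyl chloride, CC(C)(C)[Si](C)(C)Cl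
Why: Standard imidazole-promoted silylation of a primary benzylic alcohol.

Step 5
Reactants: 5 ethyl 2-[5-bromo-2-(tert-butyldimethylsilyloxy)-3-methoxyphenyl]-2-diazoacetate; 7 tert-butyl[(3,4-dimethoxyphenyl)methoxy]dimethylsilane (2.5 equiv, excess recovered)
Product: 8 ethyl (2S,3S)-2-[5-bromo-2-(tert-butyldimethylsilyloxy)-3-methoxyphenyl]-3-(tert-butyldimethylsilyloxy)-3-(3,4-dimethoxyphenyl)propanoate
Conditions: Rh2(R-PTAD)4 (dirhodium tetrakis[(R)-(1-adamantyl)(N-phthalimido)acetate], 1 mol %), 2,2-dimethylbutane, 50 °C, 5 added by syringe pump over 3 h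
Reagents that add atoms: none
Why: The divalent rhodium dimer releases N2 from 5 to give a donor/acceptor carbenoid (ring A donor, ester acceptor), whose carbon inserts into one benzylic C–H bond of 7 through a concerted, asynchronous three-centre transition state with hydride-transfer character, forming the C2–C3 bond (C8–C7 of the target) and the C2–H bond. The closest known reaction type is the enantioselective intermolecular C–H functionalisation of benzyl silyl ethers by aryldiazoacetates under chiral dirhodium tetracarboxylates (an aldol surrogate); the phthalimido amino-acid catalyst is chosen over the arylsulfonylprolinate because that ligand class is the one reported to give good enantiocontrol with benzyl ethers and to tolerate ortho-substituted donor aryl groups, although an ortho silyloxy donor extends that scope. No ring is closed. Both stereocentres are set here under catalyst control: the carboxylate ligand sphere selects the carbenoid face (C2) and which of the two enantiotopic benzylic hydrogens is transferred (C3), and the arrangement with hydrogen toward the carbenoid and ring B turned away from the catalyst should give the syn (aldol-type) product, with the ester and the silyloxy group on opposite sides of the ring A–C2–C3–ring B chain as in the target. Site selectivity for the oxygen-bearing benzylic CH2 over OCH3, Si–CH3 and ring positions rests on stabilisation of the developing positive charge by the α-oxygen and the para-methoxy group of ring B. Ring A carries bromine and not allyl so that no alkene competes, and slow addition with excess 7 should suppress carbene dimerisation.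

Step 6
Reactants: 8 ethyl (2S,3S)-2-[5-bromo-2-(tert-butyldimethylsilyloxy)-3-methoxyphenyl]-3-(tert-butyldimethylsilyloxy)-3-(3,4-dimethoxyphenyl)propanoate
Product: 9 (2R,3S)-2-[5-bromo-2-(tert-butyldimethylsilyloxy)-3-methoxyphenyl]-3-(tert-butyldimethylsilyloxy)-3-(3,4-dimethoxyphenyl)propan-1-ol (same spatial arrangement as 8; the C2 descriptor changes only through CIP ranking)
Conditions: i-Bu2AlH (3 equiv), CH2Cl2, −78 to 0 °C; aq. potassium sodium tartrate (KNaC4H4O6) work-up
Reagents that add atoms: none
Why: Hydride reduction of the ester to the primary alcohol under non-basic conditions, so the acidic α-aryl C2–H centre should not epimerise and the silyl ethers and C–Br should remain.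

Step 7
Reactants: 9 (2R,3S)-2-[5-bromo-2-(tert-butyldimethylsilyloxy)-3-methoxyphenyl]-3-(tert-butyldimethylsilyloxy)-3-(3,4-dimethoxyphenyl)propan-1-ol
Product: 10 (2R,3S)-2-[5-bromo-2-(tert-butyldimethylsilyloxy)-3-methoxyphenyl]-3-(tert-butyldimethylsilyloxy)-3-(3,4-dimethoxyphenyl)propyl 4-methylbenzenesulfonate
Conditions: TsCl, Et3N, DMAP (cat.), CH2Cl2, 0 °C to rt
Reagents that add atoms: p-toluenesulfonyl chloride, Cc1ccc(cc1)S(Cl)(=O)=O
Why: DMAP-catalysed sulfonylation of the primary alcohol; no stereocentre is involved.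

Step 8
Reactants: 10 (2R,3S)-2-[5-bromo-2-(tert-butyldimethylsilyloxy)-3-methoxyphenyl]-3-(tert-butyldimethylsilyloxy)-3-(3,4-dimethoxyphenyl)propyl 4-methylbenzenesulfonate
Product: 11 (1S,2S)-2-[5-bromo-2-(tert-butyldimethylsilyloxy)-3-methoxyphenyl]-1-(tert-butyldimethylsilyloxy)-1-(3,4-dimethoxyphenyl)propane
Conditions: LiEt3BH (4 equiv), THF, 0 °C to rt
Reagents that add atoms: none
Why: SN2 displacement of the primary tosylate by the strongly nucleophilic hydride of LiEt3BH, which is suited to β-branched primary sulfonates; C–Br and the silyl ethers should survive at or below room temperature and neither stereocentre is touched.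

Step 9
Reactants: 11 (1S,2S)-2-[5-bromo-2-(tert-butyldimethylsilyloxy)-3-methoxyphenyl]-1-(tert-butyldimethylsilyloxy)-1-(3,4-dimethoxyphenyl)propane; 12 allyltributylstannane
Product: 13 (1S,2S)-2-[5-allyl-2-(tert-butyldimethylsilyloxy)-3-methoxyphenyl]-1-(tert-butyldimethylsilyloxy)-1-(3,4-dimethoxyphenyl)propane
Conditions: Pd(PPh3)4 (5 mol %), toluene, 110 °C, degassed
Reagents that add atoms: none
Why: Stille coupling (oxidative addition of zerovalent palladium at the unhindered C–Br, transmetallation from the allylstannane, reductive elimination) under neutral conditions that should leave the silyl ethers and both stereocentres untouched.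

Step 10
Reactants: 13 (1S,2S)-2-[5-allyl-2-(tert-butyldimethylsilyloxy)-3-methoxyphenyl]-1-(tert-butyldimethylsilyloxy)-1-(3,4-dimethoxyphenyl)propane
Product: 14 (1S,2S)-2-(5-allyl-2-hydroxy-3-methoxyphenyl)-1-(3,4-dimethoxyphenyl)propan-1-ol, the target (7S,8S)
Conditions: TBAF (3 equiv), THF, 0 °C to rt; sat. aq. NH4Cl work-up
Reagents that add atoms: none
Why: Fluoride-driven cleavage of the aryl and the benzylic Si–O bonds; the absence of strong acid should prevent ionisation at C7 (and ring closure to a dihydrobenzofuran) and the mild base should not move the allyl double bond.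

**Compound list**

1 | 4-bromo-2-methoxyphenol | COc1cc(Br)ccc1O | starting material
2 | 4-bromo-2-iodo-6-methoxyphenol | COc1cc(Br)cc(I)c1O | intermediate
3 | (4-bromo-2-iodo-6-methoxyphenoxy)(tert-butyl)dimethylsilane | COc1cc(Br)cc(I)c1O[Si](C)(C)C(C)(C)C | intermediate
4 | ethyl diazoacetate | CCOC(=O)C=[N+]=[N-] | starting material
5 | ethyl 2-[5-bromo-2-(tert-butyldimethylsilyloxy)-3-methoxyphenyl]-2-diazoacetate | CCOC(=O)C(=[N+]=[N-])c1cc(Br)cc(OC)c1O[Si](C)(C)C(C)(C)C | intermediate
6 | 3,4-dimethoxybenzyl alcohol | COc1ccc(CO)cc1OC | starting material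
7 | tert-butyl[(3,4-dimethoxyphenyl)methoxy]dimethylsilane | COc1ccc(CO[Si](C)(C)C(C)(C)C)cc1OC | intermediate
8 | ethyl (2S,3S)-2-[5-bromo-2-(tert-butyldimethylsilyloxy)-3-methoxyphenyl]-3-(tert-butyldimethylsilyloxy)-3-(3,4-dimethoxyphenyl)propanoate | Brc1cc(OC)c(O[Si](C)(C)C(C)(C)C)c([C@H](C(=O)OCC)[C@H](O[Si](C)(C)C(C)(C)C)c2ccc(OC)c(OC)c2)c1 | intermediate
9 | (2R,3S)-2-[5-bromo-2-(tert-butyldimethylsilyloxy)-3-methoxyphenyl]-3-(tert-butyldimethylsilyloxy)-3-(3,4-dimethoxyphenyl)propan-1-ol | Brc1cc(OC)c(O[Si](C)(C)C(C)(C)C)c([C@H](CO)[C@H](O[Si](C)(C)C(C)(C)C)c2ccc(OC)c(OC)c2)c1 | intermediate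
10 | (2R,3S)-2-[5-bromo-2-(tert-butyldimethylsilyloxy)-3-methoxyphenyl]-3-(tert-butyldimethylsilyloxy)-3-(3,4-dimethoxyphenyl)propyl 4-methylbenzenesulfonate | Brc1cc(OC)c(O[Si](C)(C)C(C)(C)C)c([C@H](COS(=O)(=O)c3ccc(C)cc3)[C@H](O[Si](C)(C)C(C)(C)C)c2ccc(OC)c(OC)c2)c1 | intermediate
11 | (1S,2S)-2-[5-bromo-2-(tert-butyldimethylsilyloxy)-3-methoxyphenyl]-1-(tert-butyldimethylsilyloxy)-1-(3,4-dimethoxyphenyl)propane | Brc1cc(OC)c(O[Si](C)(C)C(C)(C)C)c([C@H](C)[C@H](O[Si](C)(C)C(C)(C)C)c2ccc(OC)c(OC)c2)c1 | intermediate
12 | allyltributylstannane | C=CC[Sn](CCCC)(CCCC)CCCC | starting material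
13 | (1S,2S)-2-[5-allyl-2-(tert-butyldimethylsilyloxy)-3-methoxyphenyl]-1-(tert-butyldimethylsilyloxy)-1-(3,4-dimethoxyphenyl)propane | C=CCc1cc(OC)c(O[Si](C)(C)C(C)(C)C)c([C@H](C)[C@H](O[Si](C)(C)C(C)(C)C)c2ccc(OC)c(OC)c2)c1 | intermediate
14 | (1S,2S)-2-(5-allyl-2-hydroxy-3-methoxyphenyl)-1-(3,4-dimethoxyphenyl)propan-1-ol | C=CCc1cc(OC)c(O)c([C@H](C)[C@H](O)c2ccc(OC)c(OC)c2)c1 | target

**Step count and risks**

Total step count: 10. Longest linear sequence: 9 steps (steps 1, 2, 3, 5, 6, 7, 8, 9, 10).

Steps most likely to fail: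

1. Step 5 (C–H insertion). The bulky ortho silyloxy group may twist ring A out of conjugation with the carbenoid and erode facial and diastereocontrol. Electrophilic attack of the carbenoid on the electron-rich ring B or carbene dimerisation may also outrun insertion. The fallback replaces catalyst control by an auxiliary-controlled Evans syn-aldol; it sets out from 3 and returns at 9.
   - The C–I bond of 3 is coupled with the Reformatsky reagent BrZnCH2CO2t-Bu (Pd(dba)2, P(t-Bu)3, THF, rt) to give tert-butyl 2-[5-bromo-2-(tert-butyldimethylsilyloxy)-3-methoxyphenyl]acetate F1.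
   - TFA in CH2Cl2 at 0 °C frees 2-[5-bromo-2-(tert-butyldimethylsilyloxy)-3-methoxyphenyl]acetic acid F2.
   - Its pivaloyl mixed anhydride (t-BuCOCl, Et3N, LiCl, THF) acylates (S)-4-benzyl-2-oxazolidinone to give (S)-4-benzyl-3-{2-[5-bromo-2-(tert-butyldimethylsilyloxy)-3-methoxyphenyl]acetyl}oxazolidin-2-one F3.
   - Boron enolisation (n-Bu2BOTf, i-Pr2NEt, CH2Cl2, −78 °C) and addition of commercial 3,4-dimethoxybenzaldehyde should give, through the Z-enolate and a chair transition state, (S)-4-benzyl-3-{(2S,3S)-2-[5-bromo-2-(tert-butyldimethylsilyloxy)-3-methoxyphenyl]-3-(3,4-dimethoxyphenyl)-3-hydroxypropanoyl}oxazolidin-2-one F4.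
   - TBSOTf and 2,6-lutidine convert it to (S)-4-benzyl-3-{(2S,3S)-2-[5-bromo-2-(tert-butyldimethylsilyloxy)-3-methoxyphenyl]-3-(tert-butyldimethylsilyloxy)-3-(3,4-dimethoxyphenyl)propanoyl}oxazolidin-2-one F5.
   - LiBH4 (THF, MeOH, 0 °C) removes the auxiliary reductively to give alcohol 9.

2. Step 3 (aryl iodide–diazoacetate coupling). Transmetallation and reductive elimination at the hindered ortho-silyloxy arylpalladium may be slow, so that palladium decomposes the diazo partner or begins to insert into C–Br. The fallback builds the aryl acetate first and introduces nitrogen afterwards; it sets out from 3 and returns at 5.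
   - Negishi-type coupling of the C–I bond with the Reformatsky reagent BrZnCH2CO2Et (from ethyl bromoacetate and Zn; Pd(dba)2, P(t-Bu)3, THF, rt) gives ethyl 2-[5-bromo-2-(tert-butyldimethylsilyloxy)-3-methoxyphenyl]acetate F6.
   - Regitz diazo transfer (4-acetamidobenzenesulfonyl azide, DBU, MeCN, 0 °C) then gives 5.

3. Step 8 (hydride displacement). Hydride may attack silicon of the aryl silyl ether, and the phenoxide so formed would close onto the tosylate carbon; slow substitution at the β-branched carbon may also let elimination compete. The fallback removes the oxygen by a neutral radical reduction after the bromide has been used up; it sets out from 9 and returns at 13.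
   - Stille coupling of 9 with 12 (Pd(PPh3)4, toluene, 110 °C) gives (2R,3S)-2-[5-allyl-2-(tert-butyldimethylsilyloxy)-3-methoxyphenyl]-3-(tert-butyldimethylsilyloxy)-3-(3,4-dimethoxyphenyl)propan-1-ol F7.
   - Appel-type iodination (I2, PPh3, imidazole, CH2Cl2, 0 °C) gives (2S,3S)-2-[5-allyl-2-(tert-butyldimethylsilyloxy)-3-methoxyphenyl]-3-(tert-butyldimethylsilyloxy)-3-(3,4-dimethoxyphenyl)-1-iodopropane F8.
   - n-Bu3SnH with AIBN in benzene at 80 °C reduces the C–I bond to give 13.

**Further compounds**

F1 | step 5 | tert-butyl 2-[5-bromo-2-(tert-butyldimethylsilyloxy)-3-methoxyphenyl]acetate | CC(C)(C)OC(=O)Cc1cc(Br)cc(OC)c1O[Si](C)(C)C(C)(C)C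
F2 | step 5 | 2-[5-bromo-2-(tert-butyldimethylsilyloxy)-3-methoxyphenyl]acetic acid | OC(=O)Cc1cc(Br)cc(OC)c1O[Si](C)(C)C(C)(C)C
F3 | step 5 | (S)-4-benzyl-3-{2-[5-bromo-2-(tert-butyldimethylsilyloxy)-3-methoxyphenyl]acetyl}oxazolidin-2-one | O=C(Cc1cc(Br)cc(OC)c1O[Si](C)(C)C(C)(C)C)N1[C@@H](Cc2ccccc2)COC1=O
F4 | step 5 | (S)-4-benzyl-3-{(2S,3S)-2-[5-bromo-2-(tert-butyldimethylsilyloxy)-3-methoxyphenyl]-3-(3,4-dimethoxyphenyl)-3-hydroxypropanoyl}oxazolidin-2-one | Brc1cc(OC)c(O[Si](C)(C)C(C)(C)C)c([C@H](C(=O)N3[C@@H](Cc4ccccc4)COC3=O)[C@H](O)c2ccc(OC)c(OC)c2)c1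
F5 | step 5 | (S)-4-benzyl-3-{(2S,3S)-2-[5-bromo-2-(tert-butyldimethylsilyloxy)-3-methoxyphenyl]-3-(tert-butyldimethylsilyloxy)-3-(3,4-dimethoxyphenyl)propanoyl}oxazolidin-2-one | Brc1cc(OC)c(O[Si](C)(C)C(C)(C)C)c([C@H](C(=O)N3[C@@H](Cc4ccccc4)COC3=O)[C@H](O[Si](C)(C)C(C)(C)C)c2ccc(OC)c(OC)c2)c1
F6 | step 3 | ethyl 2-[5-bromo-2-(tert-butyldimethylsilyloxy)-3-methoxyphenyl]acetate | CCOC(=O)Cc1cc(Br)cc(OC)c1O[Si](C)(C)C(C)(C)C
F7 | step 8 | (2R,3S)-2-[5-allyl-2-(tert-butyldimethylsilyloxy)-3-methoxyphenyl]-3-(tert-butyldimethylsilyloxy)-3-(3,4-dimethoxyphenyl)propan-1-ol | C=CCc1cc(OC)c(O[Si](C)(C)C(C)(C)C)c([C@H](CO)[C@H](O[Si](C)(C)C(C)(C)C)c2ccc(OC)c(OC)c2)c1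
F8 | step 8 | (2S,3S)-2-[5-allyl-2-(tert-butyldimethylsilyloxy)-3-methoxyphenyl]-3-(tert-butyldimethylsilyloxy)-3-(3,4-dimethoxyphenyl)-1-iodopropane | C=CCc1cc(OC)c(O[Si](C)(C)C(C)(C)C)c([C@H](CI)[C@H](O[Si](C)(C)C(C)(C)C)c2ccc(OC)c(OC)c2)c1
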